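All constants belong to no real substance; the result is computed.

Over the 2.5 h of this run, target forms from what has dissolved, so you hold the time against the charge of solid.

solid substrate 28 mM; gas 2.6 mM (held); time 2.5 h

    solid substrate ⇌ dissolved substrate, rate k1*(cs1 - [dissolved substrate]) while solid is left; crystals form when [dissolved substrate] > cs1 (cs1 = 10 mM, k1 = 2.95 × 10⁻⁴ s⁻¹)
    dissolved substrate + reagent → target (k2 = 3.04 M⁻¹ s⁻¹)
    gas ⇌ reagent, rate k3*(csat - [reagent]) (k3 = 0.0269 s⁻¹, csat = 2.6 mM)
    crystals ⇌ target, rate k4*(cs4 - [target]) while solid is left; crystals form when [target] > cs4 (cs4 = 13 mM, k4 = 0.00151 s⁻¹)
    2 reagent → self-condensation product (k5 = 0.0297 M⁻¹ s⁻¹)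

1. target and crystals together at 2.5 h, in percent of the solid substrate charged
2. concentration of dissolved substrate in solution at 2.5 h, in percent of saturation

- what is said of target includes crystals
- for a step with 2 of a species take k times the square, and two of it per event
- solid substrate, crystals is a solid; its amount is given per volume of the solution
- at the start none of reagent is dissolved
- at the start none of the solid substrate is in solution
- dissolved substrate means what is dissolved; the solid is not counted in it
- run time (flask): 2.5 h

The bench rule says that a suspension consumed as it dissolves goes at its flat-out rate, 10.6 mM h⁻¹, which would pass 94.8 % of this charge in the run. That rule assumes an empty solution, and a ratio of given numbers shows where it stops. Reagent at 2.6 mM clears dissolved substrate with a pseudo-first-order constant of 0.00790 s⁻¹, which is 26.8 times the dissolution coefficient, and with reagent held there and solid present, the steady share of saturation is one over one plus that ratio, so the rule stops working as the ratio comes down towards one.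

Here the ratio leaves c(dissolved substrate) at a steady 3.60 % of saturation by my reckoning. The flat-out rate is trimmed by that share to the feed, 10.2 mM h⁻¹, the rate at which solid passes into solution while solid lasts. The reagent balance permits this, since the gas can supply up to 252 mM h⁻¹, far more than the feed asks, so the feed pulls c(reagent) down by about 0.106 mM, which I neglect. Feed times time over charge gives me 91.4 %, which I take for y, leaving aside what stands dissolved.

The forecast, slightly apart from me, says 90 % and 3.8 %, with “leaving dissolution running almost flat out”.

| | y | sat |
|---|---|---|
| my reckoning | 91.4 % | 3.60 % |
| forecast | 90 % | 3.8 % |
| simulation | 89.9 % | 3.76 % |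

Take from my 91.4 % the 1.34 % of the charge standing dissolved in this flask and 90.1 % remains, against the simulated 89.9 %. What keeps this flask from a full yield is slow dissolving together with the length of the run: with fast dissolving, or with ten times the time, it goes from 89.9 % to 100 %. For a neighbour flask charged with 70 mM of solid substrate, the same feed predicts 36.0 % once its standing dissolved share is taken off, and that flask gave 36.0 % with 63.5 % still solid.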